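Assumption: compounds 1, 2, 4, 5 and 11 are taken as purchasable. The brominated phosphonate 7 is not assumed to be stocked and is made in steps 2 and 3.

## Analysis of the target

The target 15 is 2,3,4,6-tetrabromo-1H-indole. It is a planar indole whose pyrrole ring (N1, C2, C3, C3a, C7a) carries bromine on both free carbons and whose benzo ring (C3a, C4 to C7, C7a) carries bromine on C4 and C6; hydrogen remains only on N1, C5 and C7. There is no stereocentre, so the problem is regiochemical throughout. The sensitive parts are the free N–H 2,3-dibromoindole unit, which is prone to acid-, light- and air-induced decay, and the four C–Br bonds. These bonds exclude organolithium reagents, dissolving metals, hydrogenolysis and most zerovalent palladium chemistry late in the route. The hard part is the benzo-ring pattern: C4 and C6 are meta to each other and are not the positions an indole offers to an electrophile, and the C4 bromine is peri to the C3 bromine. The strategy rests on reading N1–C2(Br)–C3(Br)–C3a–C7a as a 2,3-dibromopyrrole whose other α-carbon (C7a) bears the chain C7–C6(Br)–C5–C4(Br) and whose only free β-carbon is C3a. If C4 is carried as a CBr2 terminus, C3a=C7a, C7=C6 and C5=C4 form a hexatriene; closing C3a–C4 and losing H from C3a and one Br from C4 gives the benzo ring with one bromine left on C4. The one stereochemical element to control on the way is the geometry of the open-chain C7=C6 bond, which vanishes in the product.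

## Retrosynthetic reasoning

**N1–S bond (15 from 14).** The free N–H is unmasked last, so that the acid-sensitive 2,3-dibromoindole never meets the earlier reagents. The forward reaction has to attack sulfur and leave four C–Br bonds alone.

**C3a–C4 bond (14 from 12 through 13).** The benzo ring is opened at C3a–C4 rather than at a bond of the pyrrole ring. The cut leaves an intact dibromopyrrole and an acyclic chain, so every bromine of the target is already present in 12 and no halogenation follows ring formation. The forward reaction is a thermal six-electron ring closure to 13, then loss of H from C3a and Br from C4. It needs the dibromovinyl group cis to the pyrrole across C7=C6, which means the E isomer of 12.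

**C5=C4 bond (12 from 10 and 11).** The dibromomethylene terminus is cut at its double bond, giving aldehyde 10 and carbon tetrabromide 11. The forward olefination must not disturb the C7=C6 geometry of a labile α-bromo enal.

**Oxidation level (10 from 9 from 8).** The aldehyde is traced through alcohol 9 to ester 8, because the olefination that sets C7=C6 with the required geometry is available at the ester level. The forward steps are a hydride reduction and a neutral allylic oxidation.

**C7=C6 bond (8 from 3 and 7).** This is the stereochemically decisive cut. The thermodynamically preferred isomer of an α-bromo-β-aryl acrylic system has aryl and bromine cis, which is the opposite of what the ring closure needs. A kinetically controlled olefination of aldehyde 3 with the trifluoroethyl phosphonate 7 places the pyrrole cis to the carbonyl carbon and trans to bromine. The geometry is therefore set when the bond is made and is not corrected afterwards by a photochemical isomerization of a polybrominated diene.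

**Reagent 7 (from 6, from 4 and 5).** The monobromide is reached by exhaustive bromination of 4 with 5 and reductive removal of one bromine from 6. This avoids the mixtures that direct monobromination of an active methylene gives.

**N–S bond (3 from 1 and 2).** Pyrrole 1 already holds both pyrrole bromines and the one-carbon handle at the correct positions. Sulfonylation with 2 masks N–H for the base-mediated steps, activates the aldehyde, and lowers the aromatic stabilization that the ring closure must overcome.

## Alternatives that were turned down

**Alternative 1:** The benzo ring is taken apart into three alkynes by cutting C3a–C7a, C4–C5 and C6–C7. In the forward sense the tethered ynamide diyne A1 and ethynyl(trimethyl)silane A2 are cyclotrimerized by a ruthenium or rhodium catalyst to the indoline A3, with silyl groups marking C4 and C6.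
- For: three C–C bonds and both rings form in one catalytic step, which is more bond construction per step than the chosen key step achieves.
- Against: A3 contains no bromine and is at the indoline level. It still needs two ipso bromodesilylations, dehydrogenation, two brominations of the pyrrole ring and detosylation.
- Against: in the N-sulfonyl indoline the nitrogen directs electrophiles to C5 and C7, while the silyl groups sit meta to nitrogen at C4 and C6. Ipso attack therefore competes with ordinary substitution at the very carbons that must stay C–H.
- Against: the position of the silyl group from A2 (C6 against C5) rests on sterics alone, and A1 itself takes several steps.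
- Comparison: Alternative 1 is stronger on convergence. The chosen strategy offers every bromine delivered by a starting material or reagent before the ring exists, and a single deprotection after the key step.

**Alternative 2:** The pyrrole ring is cut at C2=C3. In the forward sense the aldehyde carbon and the amide carbonyl carbon of oxamate A4 are coupled reductively by low-valent titanium (a McMurry-type closure) to give the indole ester A5.
- For: the ring closure is a known, dependable reaction type, and the benzo-ring bromines come from the arene with no regiochemical doubt. On precedent for the key step it is stronger than the chosen strategy.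
- Against: A5 has an ester where C2 needs bromine and hydrogen at C3. Saponification and a harsh decarboxylation to A6 are followed by two electrophilic brominations; the one at C3 goes against the peri C4 bromine, can overrun to C5 or C7, and exposes N–H 2-bromoindoles to the acid it releases.
- Against: the formyl group of A4 is flanked by nitrogen and bromine, and low-valent titanium may erode C–Br bonds.
- Comparison: the chosen strategy gives up the known key step and gains a route with no halogenation and no decarboxylation after the bicycle is formed.

**Alternative 3:** The N1–C2 bond is cut. In the forward sense the sulfonamide nitrogen of A7 bonds to the dibromo carbon under a carbonate base or copper catalysis and closes the pyrrole ring as the 2-bromoindole A8.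
- For: C2–Br arrives with the ring, the reaction type is known and mild, and only C3 bromination and detosylation remain. This is probably the shortest and most dependable of the four plans, and it is stronger than the chosen strategy on precedent and likely on step count.
- Against: the remaining bromination must take place on an indole deactivated by three bromines and a sulfonyl group and against the peri C4 bromine. Alternatively it follows detosylation, on an acid-sensitive N–H 2-bromoindole while acid is formed.
- Against: the arene precursor, with bromine ortho and para to the formyl group, is not a stock compound.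
- Comparison: the chosen strategy offers in its place the assembly of the crowded C3/C4 pair from a pyrrole bromine and a chain bromine, so that no electrophile has to enter a peri position, a stock dibromopyrrole as the source of half the molecule, and a benzannulation mode that would be new.

Key step: step 8

## Route

Step 1
Reactants: 1 4,5-dibromo-1H-pyrrole-2-carbaldehyde; 2 benzenesulfonyl chloride
Product: 3 4,5-dibromo-1-(phenylsulfonyl)-1H-pyrrole-2-carbaldehyde
Conditions: NaH, THF, 0 °C; then 2, 0 → 20 °C
Reagents that add atoms: benzenesulfonyl chloride, O=S(=O)(Cl)c1ccccc1
Why: The N–H of 1 is acidified by the formyl group and two bromines, so NaH gives the pyrrolide, which attacks sulfur of 2 (N-sulfonylation); the sulfonyl group masks N–H, activates the aldehyde and later lowers the aromatic stabilization of the pyrrole.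

Step 2
Reactants: 4 methyl 2-[bis(2,2,2-trifluoroethoxy)phosphoryl]acetate; 5 bromine
Product: 6 methyl 2,2-dibromo-2-[bis(2,2,2-trifluoroethoxy)phosphoryl]acetate
Conditions: Br2, aq. NaOH, 0 °C
Reagents that add atoms: bromine, BrBr
Why: The doubly activated methylene of 4 is brominated twice by hypobromite formed from Br2 and NaOH (exhaustive α-halogenation of an active methylene); going to the dibromide avoids mixtures of mono- and dibromide.

Step 3
Reactants: 6 methyl 2,2-dibromo-2-[bis(2,2,2-trifluoroethoxy)phosphoryl]acetate
Product: 7 methyl 2-bromo-2-[bis(2,2,2-trifluoroethoxy)phosphoryl]acetate (racemic)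
Conditions: SnCl2·2H2O, EtOH/H2O, 0 °C
Reagents that add atoms: none
Why: Divalent tin attacks one bromine of the doubly activated dibromide and the stabilized carbanion is protonated (halophilic reductive monodebromination); the monobromide is much harder to reduce, so the reaction should stop at 7.

Step 4
Reactants: 3 4,5-dibromo-1-(phenylsulfonyl)-1H-pyrrole-2-carbaldehyde; 7 methyl 2-bromo-2-[bis(2,2,2-trifluoroethoxy)phosphoryl]acetate
Product: 8 methyl (2E)-2-bromo-3-[4,5-dibromo-1-(phenylsulfonyl)-1H-pyrrol-2-yl]prop-2-enoate
Conditions: 7, t-BuOK, 18-crown-6, THF, −78 °C; then 3, −78 °C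
Reagents that add atoms: methyl 2-bromo-2-[bis(2,2,2-trifluoroethoxy)phosphoryl]acetate, COC(=O)C(Br)P(=O)(OCC(F)(F)F)OCC(F)(F)F
Why: Horner–Wadsworth–Emmons olefination of the Still–Gennari type: the trifluoroethyl phosphonate makes elimination from the kinetic adduct fast under non-chelating K+/18-crown-6 conditions, so the pyrrolyl group and the ester end up cis, which with bromine on the α-carbon is the E isomer; this fixes the C7=C6 geometry that step 8 needs.

Step 5
Reactants: 8 methyl (2E)-2-bromo-3-[4,5-dibromo-1-(phenylsulfonyl)-1H-pyrrol-2-yl]prop-2-enoate
Product: 9 (2E)-2-bromo-3-[4,5-dibromo-1-(phenylsulfonyl)-1H-pyrrol-2-yl]prop-2-en-1-ol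
Conditions: i-Bu2AlH, CH2Cl2, −78 °C
Reagents that add atoms: none
Why: Two hydride transfers from i-Bu2AlH reduce the ester to the allylic alcohol (1,2-reduction) at a temperature at which the vinyl and pyrrole bromides and the sulfonamide are inert; the alkene geometry is not involved.

Step 6
Reactants: 9 (2E)-2-bromo-3-[4,5-dibromo-1-(phenylsulfonyl)-1H-pyrrol-2-yl]prop-2-en-1-ol
Product: 10 (2E)-2-bromo-3-[4,5-dibromo-1-(phenylsulfonyl)-1H-pyrrol-2-yl]prop-2-enal
Conditions: activated MnO2 (excess), CH2Cl2, 20 °C, dark
Reagents that add atoms: none
Why: Activated MnO2 oxidizes the allylic alcohol selectively under neutral heterogeneous conditions (allylic oxidation), which should preserve the less stable E geometry; the enal is carried on at once without exposure to light, acid or nucleophiles.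

Step 7
Reactants: 10 (2E)-2-bromo-3-[4,5-dibromo-1-(phenylsulfonyl)-1H-pyrrol-2-yl]prop-2-enal; 11 carbon tetrabromide
Product: 12 2,3-dibromo-1-(phenylsulfonyl)-5-[(1E)-2,4,4-tribromobuta-1,3-dien-1-yl]-1H-pyrrole
Conditions: CBr4, PPh3, Zn dust, CH2Cl2, 20 °C (ylide preformed); then 10, 0 °C, dark
Reagents that add atoms: carbon tetrabromide, BrC(Br)(Br)Br
Why: Ramirez dibromo-olefination (the first stage of the Corey–Fuchs sequence): Ph3P=CBr2, preformed with zinc so that neither free phosphine nor a phosphorus–bromine by-product meets the enal, converts the aldehyde into the 1,1-dibromoalkene; C7=C6 is not touched and stays E.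

Step 8
Reactants: 12 2,3-dibromo-1-(phenylsulfonyl)-5-[(1E)-2,4,4-tribromobuta-1,3-dien-1-yl]-1H-pyrrole
Product: 14 2,3,4,6-tetrabromo-1-(phenylsulfonyl)-1H-indole, via 2,3,4,4,6-pentabromo-1-(phenylsulfonyl)-3a,4-dihydro-1H-indole 13 (not isolated)
Conditions: 1,2-dichlorobenzene (0.02 M), 2,6-di-tert-butyl-4-methylpyridine, 180–210 °C, sealed tube, Ar, dark
Reagents that add atoms: none
Why: Proposed new method: the pyrrole C3a=C7a bond, C7=C6 and C5=C4 of 12 form a cis-hexatriene that should close thermally in the disrotatory six-electron mode at C3a–C4 to the dihydroindole 13, whose doubly allylic C3a–H and one C4–Br are then lost as HBr (ionization of C4–Br assisted by the nitrogen-terminated diene, or E2 with the pyridine base) to give the aromatic indole 14. The closest known reaction type is the thermal six-electron electrocyclization of 2-dienyl- and 2,3-divinyl-pyrroles and -indoles followed by oxidation or by loss of a small molecule; a gem-dibromide terminus as carrier of the leaving group has not been shown on this substrate class. The one ring closed is the six-membered carbocycle, formed through the helical s-cis,s-cis conformer in which C7–H, not C6–Br, faces the sulfonyl group. The only stereocentre created, C3a of 13, arises as a racemate from the two equally populated helical senses of the achiral triene and is erased by the elimination. Site selectivity needs no control because C3a is the only unsubstituted pyrrole carbon next to the chain, and the required cis arrangement of pyrrole and dibromovinyl group across C7=C6 is the E geometry set in step 4. Bromine at C4 is retained because the terminus carries two bromines: either may leave and the other stays. The closure is uphill and reversible (pyrrole aromaticity is lost, one C4 bromine points inward and C3 carries bromine), so the irreversible aromatizing elimination has to pull it through; the sulfonyl group lowers the aromatic penalty, and the hindered, weakly basic pyridine takes up HBr without attacking the dibromovinyl group.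

Step 9
Reactants: 14 2,3,4,6-tetrabromo-1-(phenylsulfonyl)-1H-indole
Product: 15 2,3,4,6-tetrabromo-1H-indole
Conditions: Bu4NF, THF, 20 → 60 °C; aqueous work-up, exclusion of acid and light
Reagents that add atoms: none
Why: Fluoride attacks sulfur and expels the indolide (nucleophilic N-desulfonylation); four bromines make this anion a very good leaving group, so mild conditions should suffice, and protonation on work-up gives 15.

## Compound list

1 | 4,5-dibromo-1H-pyrrole-2-carbaldehyde | O=Cc1cc(Br)c(Br)[nH]1 | starting material
2 | benzenesulfonyl chloride | O=S(=O)(Cl)c1ccccc1 | starting material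
3 | 4,5-dibromo-1-(phenylsulfonyl)-1H-pyrrole-2-carbaldehyde | O=Cc1cc(Br)c(Br)n1S(=O)(=O)c1ccccc1 | intermediate
4 | methyl 2-[bis(2,2,2-trifluoroethoxy)phosphoryl]acetate | COC(=O)CP(=O)(OCC(F)(F)F)OCC(F)(F)F | starting material
5 | bromine | BrBr | starting material
6 | methyl 2,2-dibromo-2-[bis(2,2,2-trifluoroethoxy)phosphoryl]acetate | COC(=O)C(Br)(Br)P(=O)(OCC(F)(F)F)OCC(F)(F)F | intermediate
7 | methyl 2-bromo-2-[bis(2,2,2-trifluoroethoxy)phosphoryl]acetate (racemic) | COC(=O)C(Br)P(=O)(OCC(F)(F)F)OCC(F)(F)F | intermediate
8 | methyl (2E)-2-bromo-3-[4,5-dibromo-1-(phenylsulfonyl)-1H-pyrrol-2-yl]prop-2-enoate | COC(=O)/C(Br)=C\c1cc(Br)c(Br)n1S(=O)(=O)c1ccccc1 | intermediate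
9 | (2E)-2-bromo-3-[4,5-dibromo-1-(phenylsulfonyl)-1H-pyrrol-2-yl]prop-2-en-1-ol | OC/C(Br)=C\c1cc(Br)c(Br)n1S(=O)(=O)c1ccccc1 | intermediate
10 | (2E)-2-bromo-3-[4,5-dibromo-1-(phenylsulfonyl)-1H-pyrrol-2-yl]prop-2-enal | O=C/C(Br)=C\c1cc(Br)c(Br)n1S(=O)(=O)c1ccccc1 | intermediate
11 | carbon tetrabromide | BrC(Br)(Br)Br | starting material
12 | 2,3-dibromo-1-(phenylsulfonyl)-5-[(1E)-2,4,4-tribromobuta-1,3-dien-1-yl]-1H-pyrrole | O=S(=O)(c1ccccc1)n1c(Br)c(Br)cc1/C=C(/Br)C=C(Br)Br | intermediate
13 | 2,3,4,4,6-pentabromo-1-(phenylsulfonyl)-3a,4-dihydro-1H-indole (racemic, not isolated) | O=S(=O)(c1ccccc1)N1C(Br)=C(Br)C2C1=CC(Br)=CC2(Br)Br | intermediate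
14 | 2,3,4,6-tetrabromo-1-(phenylsulfonyl)-1H-indole | O=S(=O)(c1ccccc1)n1c(Br)c(Br)c2c(Br)cc(Br)cc12 | intermediate
15 | 2,3,4,6-tetrabromo-1H-indole | Brc1cc(Br)c2c(Br)c(Br)[nH]c2c1 | target

## Step count and least certain steps

Total step count: 9. Longest linear sequence: 8 steps (from phosphonate 4 through steps 2 to 9); 7 steps from pyrrole 1.

**Step 8 (key step, proposed new method).**
- Risk: the ring may fail to close below the temperature at which 12 decays. The barrier is raised by the loss of pyrrole aromaticity, by the inward bromine at C4 and by the bromine on C3.
- Competing processes: thermal loss of HBr from the dibromovinyl group to a bromoalkyne, C–Br homolysis, and isomerization about C7=C6 to the geometry that cannot close.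
- Fallback (known chemistry, from 12, rejoining at 14): DBU in acetonitrile at 20 °C should remove HBr across C5–C4 only, because that H/Br pair is anti whereas the C7–H/C6–Br pair is syn. This gives the bromoalkyne 2,3-dibromo-5-[(1E)-2,4-dibromobut-1-en-3-yn-1-yl]-1-(phenylsulfonyl)-1H-pyrrole F1. Catalytic InCl3 in toluene at 80–100 °C should then effect a 6-endo-dig hydroarylation: the activated bromoalkyne is attacked at its bromine-bearing carbon by the free pyrrole carbon, and rearomatization with protodemetalation leaves H on C5 and Br on C4, which is 14.
- Basis of the fallback: this is the known Lewis-acid-catalyzed cycloisomerization of aryl-tethered haloalkynes to haloarenes. InCl3 is chosen because π-acids that act through vinylidene intermediates can shift the halogen to the neighbouring carbon. The electron-poor pyrrole is a weak nucleophile, so forcing conditions may be needed.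

**Step 4.**
- Risk: erosion of the kinetic geometric selectivity with a hindered, electron-poor heteroaryl aldehyde, and cleavage of the N–S bond by adventitious alkoxide.
- Fallback (from 3, rejoining at 12): the selective olefination is replaced by a thermodynamic one followed by geometric correction.
  - The stabilized ylide 2-bromo-2-(triphenylphosphoranylidene)acetaldehyde F2 is made from commercial (triphenylphosphoranylidene)acetaldehyde with Br2 and then Et3N.
  - F2 reacts with 3 in toluene at 80 °C to give the thermodynamic enal (2Z)-2-bromo-3-[4,5-dibromo-1-(phenylsulfonyl)-1H-pyrrol-2-yl]prop-2-enal F3.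
  - The conditions of step 7 convert F3 into 2,3-dibromo-1-(phenylsulfonyl)-5-[(1Z)-2,4,4-tribromobuta-1,3-dien-1-yl]-1H-pyrrole F4.
  - Triplet sensitization (thioxanthone, 405 nm, acetonitrile) should enrich the more twisted E isomer 12, which is separated while F4 is recycled. The position of the photostationary state is not assured.

**Step 7.**
- Risk: scrambling of the C7=C6 geometry of the labile enal 10 by reversible conjugate addition of phosphine or bromide before the olefination occurs.
- Fallback (from 10, rejoining at 12): the ylide is replaced by carbonyl addition and reductive elimination, with no phosphine present.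
  - CBr4 11 and SnF2 in DMSO at 20 °C add a tribromomethyl group to the aldehyde to give (3E)-1,1,1,3-tetrabromo-4-[4,5-dibromo-1-(phenylsulfonyl)-1H-pyrrol-2-yl]but-3-en-2-ol F5.
  - Ac2O, pyridine and catalytic DMAP give (3E)-1,1,1,3-tetrabromo-4-[4,5-dibromo-1-(phenylsulfonyl)-1H-pyrrol-2-yl]but-3-en-2-yl acetate F6.
  - Zn in AcOH/THF at 0 °C inserts into the most reducible C–Br bond and expels acetate, giving the dibromoalkene 12.

**Step 3.**
- Risk: over-reduction back to 4, and solvolysis of the activated trifluoroethyl phosphonate esters in the aqueous media of steps 2 and 3.
- Fallback (from 4, rejoining at 8): the brominated phosphonate is not isolated. The anion of 4 (NaH, THF, 0 °C) is treated with Br2, one further equivalent of t-BuOK with 18-crown-6 is added at −78 °C so that dibromide and unbrominated phosphonate comproportionate to the anion of 7, and aldehyde 3 is added to give 8. This fallback makes no compound outside the list (F0).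

## Further compounds

F1 | step 8 | 2,3-dibromo-5-[(1E)-2,4-dibromobut-1-en-3-yn-1-yl]-1-(phenylsulfonyl)-1H-pyrrole | O=S(=O)(c1ccccc1)n1c(Br)c(Br)cc1/C=C(/Br)C#CBr
F2 | step 4 | 2-bromo-2-(triphenylphosphoranylidene)acetaldehyde | O=CC(Br)=P(c1ccccc1)(c1ccccc1)c1ccccc1
F3 | step 4 | (2Z)-2-bromo-3-[4,5-dibromo-1-(phenylsulfonyl)-1H-pyrrol-2-yl]prop-2-enal | O=C/C(Br)=C/c1cc(Br)c(Br)n1S(=O)(=O)c1ccccc1
F4 | step 4 | 2,3-dibromo-1-(phenylsulfonyl)-5-[(1Z)-2,4,4-tribromobuta-1,3-dien-1-yl]-1H-pyrrole | O=S(=O)(c1ccccc1)n1c(Br)c(Br)cc1/C=C(\Br)C=C(Br)Br
F5 | step 7 | (3E)-1,1,1,3-tetrabromo-4-[4,5-dibromo-1-(phenylsulfonyl)-1H-pyrrol-2-yl]but-3-en-2-ol (racemic) | OC(/C(Br)=C\c1cc(Br)c(Br)n1S(=O)(=O)c1ccccc1)C(Br)(Br)Br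
F6 | step 7 | (3E)-1,1,1,3-tetrabromo-4-[4,5-dibromo-1-(phenylsulfonyl)-1H-pyrrol-2-yl]but-3-en-2-yl acetate (racemic) | CC(=O)OC(/C(Br)=C\c1cc(Br)c(Br)n1S(=O)(=O)c1ccccc1)C(Br)(Br)Br
F0 | step 3 | none | none
A1 | alternative 1 | N-ethynyl-4-methyl-N-[4-(trimethylsilyl)but-3-yn-1-yl]benzenesulfonamide | Cc1ccc(cc1)S(=O)(=O)N(C#C)CCC#C[Si](C)(C)C
A2 | alternative 1 | ethynyl(trimethyl)silane | C#C[Si](C)(C)C
A3 | alternative 1 | 1-tosyl-4,6-bis(trimethylsilyl)indoline | Cc1ccc(cc1)S(=O)(=O)N1CCc2c1cc(cc2[Si](C)(C)C)[Si](C)(C)C
A4 | alternative 2 | ethyl 2-[(3,5-dibromo-2-formylphenyl)amino]-2-oxoacetate | CCOC(=O)C(=O)Nc1cc(Br)cc(Br)c1C=O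
A5 | alternative 2 | ethyl 4,6-dibromo-1H-indole-2-carboxylate | CCOC(=O)c1cc2c(Br)cc(Br)cc2[nH]1
A6 | alternative 2 | 4,6-dibromo-1H-indole | Brc1cc(Br)c2cc[nH]c2c1
A7 | alternative 3 | N-[3,5-dibromo-2-(2,2-dibromoethenyl)phenyl]-4-methylbenzenesulfonamide | Cc1ccc(cc1)S(=O)(=O)Nc1cc(Br)cc(Br)c1C=C(Br)Br
A8 | alternative 3 | 2,4,6-tribromo-1-tosyl-1H-indole | Cc1ccc(cc1)S(=O)(=O)n1c(Br)cc2c(Br)cc(Br)cc12
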